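The easy step is a count of equivalents: the flask holds [reagent in the second phase]/[substrate] = 0.700, so the reagent is the limiting reagent.

- Wednesday's: substrate 20 mM; reagent in the second phase 28 mM; run made earlier
- flask: substrate 20 mM; reagent in the second phase 14.0 mM; time 3.0 h; volume of the second phase over the first 0.25

- Wednesday's (time / min: target / %, substrate / %): 3.00: 0, 100; 6.00: 4, 100; 15.0: 7, 86; 40.0: 29, 61

(readings scatter by 1.5 percentage points)

- in the second phase: reagent in the second phase; everything else is in the first
- charges count per volume of the first phase; a concentration in a rate is the amount of a species over the volume of its own phase; every rate counts per litre of the first phase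
- the earlier runs hold the two phases in the same ratio of volumes as the flask asked about

1. how much target there is at 3.0 h, in percent of the substrate charged
2. the change that raises the amount of target at 3.0 h, in percent of the substrate charged most ("none" if none brings more than 2 percentage points) (birch / ash / none)
3. amount of target at 3.0 h, in percent of the substrate charged, after ash

- birch: doubling the amount of reagent in the second phase, all else as stated
- ash: doubling the transfer coefficient of the reagent in the second phase, all else as stated

But a count gives a ceiling and no pace, so the pace has to come from Wednesday's run. Between 15.0 min and 40.0 min its substrate falls from 86% to 61%, and that loss over its reagent charge reads as a coefficient of 0.00714 min⁻¹, a rough reading. Taken as first-order in unspent reagent, this makes 1.29 turnovers in 3.0 h. So 50.6% is the reckoned loss in the flask: the spent equivalents, substrate lost per substrate charged. Wednesday's last reading puts 74.4% of lost substrate in target, so this reckoning commits to about 37.6% of target. Doubling the turnovers lifts the spent equivalents to 64.7%, whereas doubling the charge takes the reckoned figure to 100%, the substrate charged, so this reckoning picks birch.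

The forecast, which judges the loss “looks limited by reagent transfer”, gives 53%, picks birch, and gives 65% after ash.

The simulation gives 25.4% of target; birch adds 4.5 percentage points, ash adds 0.61 points, and 26.0% stands after ash.

    reagent in the reaction phase ⇌ reagent in the second phase, rate k1*([reagent in the reaction phase] - [reagent in the second phase]/K1) per volume of the first phase (partition coefficient = 2.10, kL = 0.00836 min⁻¹)
    substrate + reagent in the reaction phase → target (k = 4.19 L mol⁻¹ min⁻¹)
    reagent in the reaction phase + target → over-reacted product (k = 1.02 L mol⁻¹ min⁻¹)
    reagent in the reaction phase + target → over-reaction product (k = 1.10 L mol⁻¹ min⁻¹)
    target ⇌ isomer of the product (K = 0.960, k = 0.0190 min⁻¹)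

The flask loses 54.8% of its substrate against the reckoned 50.6%, so the shortfall of target against the reckoned figure lies in the share that stays target. Part of that shortfall comes from target turning into isomer of the product, both ways: the flask without that step gives 42.9% of target, and with it the isomer of the product stands at 22.2%. The same turnovers on the neighbour flask with 50 mM of substrate give spent equivalents of 20.3%, and that neighbour flask loses 24.8%.

(The data come from a simulation for an exercise, noise included.)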